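## Retrosynthetic overview

1. Target 22 ⇐ protected lactone 21 by one mild acid step (C14 acetal → enal, C15 silyl ether → alcohol).
2. 21 ⇐ open-chain bromo ester aldehyde 18 in one flask: first the ten-membered carbocycle by C6–C7 bond formation (the farnesyl C1–C10 bond made by the germacrene cyclase), then the γ-lactone by attack of the new C6 alkoxide on the C12 ester. The C8 isovalerate is the only stereocentre and sets C6 and C7.
3. 18 ⇐ dialdehyde 14 + methyl propiolate (C11–C13); 14 ⇐ Z-vinyl iodide 4 (C4–C6, C15) + diene 10 by B-alkyl Suzuki coupling at C3–C4.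
4. 10 ⇐ vinyl anion (C2–C3) + 3,3-diethoxypropyne 5 (C1, C10, C14) + (R)-glycidyl PMB ether 6 (C7–C9) in one carbocupration/epoxide-opening step that fixes the C1=C10 geometry and brings in C8.
5. Ring order: ten-membered carbocycle, then lactone.

Locants C1–C15 are germacrane locants of the target: C6 lactone O–CH, C7 ring CH bearing C11, C8 CH–O-isovalerate, C10/C14 the C(CHO) unit, C4/C15 the C(CH2OH) unit, C11/C12/C13 lactone α-carbon, carbonyl and exo-methylene.

Assumption: epoxide 6 is bought as the single R enantiomer.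

## Route

Step 1
Reactants: 1 but-2-yne-1,4-diol
Product: 2 4-{[tert-butyl(dimethyl)silyl]oxy}but-2-yn-1-ol
Conditions: TBSCl (0.33 equiv), imidazole, THF, 0 °C → rt (diol in excess)
Reagents that add atoms: tert-butyldimethylsilyl chloride, CC(C)(C)[Si](C)(C)Cl
Why: Statistical monosilylation (silyl ether formation) of a symmetrical diol used in excess leaves one free hydroxyl to direct the next step.

Step 2
Reactants: 2 4-{[tert-butyl(dimethyl)silyl]oxy}but-2-yn-1-ol
Product: 4 (2Z)-4-{[tert-butyl(dimethyl)silyl]oxy}-3-iodobut-2-en-1-ol, via sodium oxaaluminate 3 (not isolated)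
Conditions: NaAlH2(OCH2CH2OMe)2, THF, 0 °C; then I2, −78 → 0 °C
Reagents that add atoms: iodine, [I][I]
Why: Hydroxyl-directed trans-hydroalumination of the propargylic alcohol places aluminium on the distal alkyne carbon cis to CH2OH, and iodinolysis with retention gives the Z iodide that fixes the C4=C5 geometry (C15 trans to C6).

Step 3
Reactants: 5 3,3-diethoxyprop-1-yne; 6 (2R)-2-{[(4-methoxyphenyl)methoxy]methyl}oxirane
Product: 9 (2R,4E)-4-(diethoxymethyl)-1-[(4-methoxyphenyl)methoxy]hepta-4,6-dien-2-ol, via lithium bis(dienyl)cuprate 7 (not isolated), via lithium alkoxide 8 (not isolated)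
Conditions: CH2=CHBr, t-BuLi, Et2O, −78 °C; CuBr·SMe2, −45 °C; 5 (2 equiv per Cu), −45 °C; then 6, −45 → −25 °C; aq NH4Cl/NH3
Reagents that add atoms: vinyl bromide, C=CBr
Why: Proposed new method: syn-carbocupration of the acetylenic acetal by lithium divinylcuprate (Normant-type carbocupration, copper ending on the acetal-bearing carbon cis to the new vinyl group) gives an alkenylcuprate that is configurationally stable at low temperature and should open the glycidyl ether at its CH2 terminus with retention at the alkenyl carbon, so the C1=C10 geometry comes from the syn addition and C8 from the epoxide; the closest known reactions are the alkylation of such α-acetal alkenylcuprates with alkyl halides and cuprate openings of glycidyl ethers.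

Step 4
Reactants: 9 (2R,4E)-4-(diethoxymethyl)-1-[(4-methoxyphenyl)methoxy]hepta-4,6-dien-2-ol
Product: 10 (2R,4E)-4-(diethoxymethyl)-1-[(4-methoxyphenyl)methoxy]hepta-4,6-dien-2-yl 3-methylbutanoate
Conditions: Me2CHCH2COCl, pyridine, DMAP (cat.), CH2Cl2, 0 °C → rt
Reagents that add atoms: 3-methylbutanoyl chloride, CC(C)CC(=O)Cl
Why: DMAP-catalysed acylation (nucleophilic acyl transfer) of the secondary alcohol installs the native ester without touching the C8 stereocentre.

Step 5
Reactants: 10 (2R,4E)-4-(diethoxymethyl)-1-[(4-methoxyphenyl)methoxy]hepta-4,6-dien-2-yl 3-methylbutanoate; 4 (2Z)-4-{[tert-butyl(dimethyl)silyl]oxy}-3-iodobut-2-en-1-ol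
Product: 12 (2R,4E,8E)-8-({[tert-butyl(dimethyl)silyl]oxy}methyl)-4-(diethoxymethyl)-10-hydroxy-1-[(4-methoxyphenyl)methoxy]deca-4,8-dien-2-yl 3-methylbutanoate, via B-alkyl-9-BBN adduct 11 (not isolated)
Conditions: 9-BBN-H, THF, 0 °C → rt; then 4, PdCl2(dppf) (5 mol %), AsPh3, Cs2CO3, DMF/H2O, rt
Reagents that add atoms: none
Why: 9-BBN-H hydroborates only the monosubstituted terminus of the diene (anti-Markovnikov), and the primary alkylborane undergoes B-alkyl Suzuki–Miyaura coupling with the vinyl iodide with retention of its Z geometry, forming C3–C4.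

Step 6
Reactants: 12 (2R,4E,8E)-8-({[tert-butyl(dimethyl)silyl]oxy}methyl)-4-(diethoxymethyl)-10-hydroxy-1-[(4-methoxyphenyl)methoxy]deca-4,8-dien-2-yl 3-methylbutanoate
Product: 13 (2R,4E,8E)-8-({[tert-butyl(dimethyl)silyl]oxy}methyl)-4-(diethoxymethyl)-1,10-dihydroxydeca-4,8-dien-2-yl 3-methylbutanoate
Conditions: DDQ, CH2Cl2/pH 7 phosphate buffer, 0 °C; used crude
Reagents that add atoms: none
Why: Oxidative PMB-ether cleavage by DDQ under buffered conditions spares the silyl ether, the acetal and the ester, and any over-oxidation of the allylic alcohol converges in the next step.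

Step 7
Reactants: 13 (2R,4E,8E)-8-({[tert-butyl(dimethyl)silyl]oxy}methyl)-4-(diethoxymethyl)-1,10-dihydroxydeca-4,8-dien-2-yl 3-methylbutanoate
Product: 14 (2R,4E,8E)-8-({[tert-butyl(dimethyl)silyl]oxy}methyl)-4-(diethoxymethyl)-1,10-dioxodeca-4,8-dien-2-yl 3-methylbutanoate
Conditions: TEMPO (20 mol %), PhI(OAc)2 (2.4 equiv), CH2Cl2, rt
Reagents that add atoms: none
Why: Oxoammonium (TEMPO) oxidation stops at the aldehyde for both primary alcohols under non-basic conditions that protect the α-acyloxy aldehyde from epimerisation and acyl migration.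

Step 8
Reactants: 14 (2R,4E,8E)-8-({[tert-butyl(dimethyl)silyl]oxy}methyl)-4-(diethoxymethyl)-1,10-dioxodeca-4,8-dien-2-yl 3-methylbutanoate
Product: 16 methyl (4R,6E,10E)-10-({[tert-butyl(dimethyl)silyl]oxy}methyl)-6-(diethoxymethyl)-3-hydroxy-2-methylidene-4-[(3-methylbutanoyl)oxy]-12-oxododeca-6,10-dienoate (both C3 epimers), via aluminium alkoxide 15 (not isolated)
Conditions: iBu2AlH, N-methylmorpholine N-oxide, methyl propiolate, THF, 0 °C; then 14, −78 → −20 °C; cold aq NH4Cl
Reagents that add atoms: methyl propiolate, C#CC(=O)OC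
Why: Hydroalumination of methyl propiolate gives an α-(methoxycarbonyl)vinylalane whose 1,2-addition (a Morita–Baylis–Hillman adduct made by vinylmetal addition) should select the more electrophilic non-conjugated α-acyloxy aldehyde over the hindered conjugated C6 aldehyde, and the uncontrolled carbinol centre is erased in step 9.

Step 9
Reactants: 16 methyl (4R,6E,10E)-10-({[tert-butyl(dimethyl)silyl]oxy}methyl)-6-(diethoxymethyl)-3-hydroxy-2-methylidene-4-[(3-methylbutanoyl)oxy]-12-oxododeca-6,10-dienoate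
Product: 18 methyl (2Z,4R,6E,10E)-2-(bromomethyl)-10-({[tert-butyl(dimethyl)silyl]oxy}methyl)-6-(diethoxymethyl)-4-[(3-methylbutanoyl)oxy]-12-oxododeca-2,6,10-trienoate, via alkoxysulfonium bromide 17 (not isolated)
Conditions: NBS, Me2S, CH2Cl2, 0 °C (premixed); then 16, 0 °C → rt
Reagents that add atoms: N-bromosuccinimide, O=C1CCC(=O)N1Br
Why: Corey–Kim-type activation of the allylic alcohol followed by SN2' attack of bromide gives the thermodynamically preferred Z 2-(bromomethyl)enoate and removes the C7 carbinol centre.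

Step 10
Reactants: 18 methyl (2Z,4R,6E,10E)-2-(bromomethyl)-10-({[tert-butyl(dimethyl)silyl]oxy}methyl)-6-(diethoxymethyl)-4-[(3-methylbutanoyl)oxy]-12-oxododeca-2,6,10-trienoate
Product: 21 (3aR,4R,6E,10E,11aR)-10-({[tert-butyl(dimethyl)silyl]oxy}methyl)-6-(diethoxymethyl)-3-methylidene-2-oxo-2,3,3a,4,5,8,9,11a-octahydrocyclodeca[b]furan-4-yl 3-methylbutanoate, via allylchromium dichloride 19 (not isolated), via chromium alkoxide 20 (not isolated)
Conditions: CrCl2 (8 equiv), THF, 2 mM, 18 added over 10 h, 25 °C then 40 °C; H2O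
Reagents that add atoms: none
Why: Intramolecular Nozaki–Hiyama-type chromium Barbier allylation forms the C6–C7 bond through a chair transition state with C5 and C8 equatorial (anti addition, hence the trans ring fusion), in which C8–H eclipses the allyl plane to avoid allylic strain with the ester and the aldehyde is predicted to attack anti to C9 on the face of the acyloxy group (which can also bind chromium), giving 6R,7R from 8R, after which the chromium alkoxide closes the lactone on the methyl ester.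

Step 11
Reactants: 21 (3aR,4R,6E,10E,11aR)-10-({[tert-butyl(dimethyl)silyl]oxy}methyl)-6-(diethoxymethyl)-3-methylidene-2-oxo-2,3,3a,4,5,8,9,11a-octahydrocyclodeca[b]furan-4-yl 3-methylbutanoate
Product: 22 (3aR,4R,6E,10E,11aR)-6-formyl-10-(hydroxymethyl)-3-methylidene-2-oxo-2,3,3a,4,5,8,9,11a-octahydrocyclodeca[b]furan-4-yl 3-methylbutanoate (CNP0345200.3)
Conditions: AcOH/THF/H2O (3:1:1), 30 °C
Reagents that add atoms: water, O
Why: Mild aqueous acid hydrolyses the α,β-unsaturated diethyl acetal to the thermodynamically preferred enal and cleaves the primary allylic silyl ether without touching the lactone, the ester or the three stereocentres.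

## Compound list

1 | but-2-yne-1,4-diol | OCC#CCO | starting material
2 | 4-{[tert-butyl(dimethyl)silyl]oxy}but-2-yn-1-ol | CC(C)(C)[Si](C)(C)OCC#CCO | intermediate
3 | sodium oxaaluminate from trans-hydroalumination of 2 (Al on the carbon bearing CH2OTBS, chelated by the alkoxide, two 2-methoxyethoxy ligands) | [Na+].COCCO[Al-]1(OCCOC)OCC=C1CO[Si](C)(C)C(C)(C)C | intermediate
4 | (2Z)-4-{[tert-butyl(dimethyl)silyl]oxy}-3-iodobut-2-en-1-ol | OC/C=C(\I)CO[Si](C)(C)C(C)(C)C | intermediate
5 | 3,3-diethoxyprop-1-yne | C#CC(OCC)OCC | starting material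
6 | (2R)-2-{[(4-methoxyphenyl)methoxy]methyl}oxirane | COc1ccc(COC[C@H]2CO2)cc1 | starting material
7 | lithium bis[(1Z)-1-(diethoxymethyl)buta-1,3-dien-1-yl]cuprate | C=C/C=C(\[Cu-]\C(=C/C=C)C(OCC)OCC)C(OCC)OCC.[Li+] | intermediate
8 | lithium (2R,4E)-4-(diethoxymethyl)-1-[(4-methoxyphenyl)methoxy]hepta-4,6-dien-2-olate | COc1ccc(COC[C@H]([O-])C/C(=C\C=C)C(OCC)OCC)cc1.[Li+] | intermediate
9 | (2R,4E)-4-(diethoxymethyl)-1-[(4-methoxyphenyl)methoxy]hepta-4,6-dien-2-ol | COc1ccc(COC[C@H](O)C/C(=C\C=C)C(OCC)OCC)cc1 | intermediate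
10 | (2R,4E)-4-(diethoxymethyl)-1-[(4-methoxyphenyl)methoxy]hepta-4,6-dien-2-yl 3-methylbutanoate | COc1ccc(COC[C@H](OC(=O)CC(C)C)C/C(=C\C=C)C(OCC)OCC)cc1 | intermediate
11 | B-alkyl-9-borabicyclo[3.3.1]nonane from 10 (boron on the former terminal diene carbon, C3) | COc1ccc(COC[C@H](OC(=O)CC(C)C)C/C(=C\CCB2C3CCCC2CCC3)C(OCC)OCC)cc1 | intermediate
12 | (2R,4E,8E)-8-({[tert-butyl(dimethyl)silyl]oxy}methyl)-4-(diethoxymethyl)-10-hydroxy-1-[(4-methoxyphenyl)methoxy]deca-4,8-dien-2-yl 3-methylbutanoate | OC/C=C(/CO[Si](C)(C)C(C)(C)C)CC/C=C(\C[C@@H](OC(=O)CC(C)C)COCc1ccc(OC)cc1)C(OCC)OCC | intermediate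
13 | (2R,4E,8E)-8-({[tert-butyl(dimethyl)silyl]oxy}methyl)-4-(diethoxymethyl)-1,10-dihydroxydeca-4,8-dien-2-yl 3-methylbutanoate | OC/C=C(/CO[Si](C)(C)C(C)(C)C)CC/C=C(\C[C@@H](OC(=O)CC(C)C)CO)C(OCC)OCC | intermediate
14 | (2R,4E,8E)-8-({[tert-butyl(dimethyl)silyl]oxy}methyl)-4-(diethoxymethyl)-1,10-dioxodeca-4,8-dien-2-yl 3-methylbutanoate | O=C/C=C(/CO[Si](C)(C)C(C)(C)C)CC/C=C(\C[C@@H](OC(=O)CC(C)C)C=O)C(OCC)OCC | intermediate
15 | diisobutylaluminium alkoxide of 16 | O=C/C=C(/CO[Si](C)(C)C(C)(C)C)CC/C=C(\C[C@@H](OC(=O)CC(C)C)C(O[Al](CC(C)C)CC(C)C)C(=C)C(=O)OC)C(OCC)OCC | intermediate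
16 | methyl (4R,6E,10E)-10-({[tert-butyl(dimethyl)silyl]oxy}methyl)-6-(diethoxymethyl)-3-hydroxy-2-methylidene-4-[(3-methylbutanoyl)oxy]-12-oxododeca-6,10-dienoate (both C3 epimers) | O=C/C=C(/CO[Si](C)(C)C(C)(C)C)CC/C=C(\C[C@@H](OC(=O)CC(C)C)C(O)C(=C)C(=O)OC)C(OCC)OCC | intermediate
17 | O-(dimethylsulfonio) derivative of 16, bromide salt | O=C/C=C(/CO[Si](C)(C)C(C)(C)C)CC/C=C(\C[C@@H](OC(=O)CC(C)C)C(O[S+](C)C)C(=C)C(=O)OC)C(OCC)OCC.[Br-] | intermediate
18 | methyl (2Z,4R,6E,10E)-2-(bromomethyl)-10-({[tert-butyl(dimethyl)silyl]oxy}methyl)-6-(diethoxymethyl)-4-[(3-methylbutanoyl)oxy]-12-oxododeca-2,6,10-trienoate | O=C/C=C(/CO[Si](C)(C)C(C)(C)C)CC/C=C(\C[C@@H](OC(=O)CC(C)C)/C=C(\CBr)C(=O)OC)C(OCC)OCC | intermediate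
19 | allylchromium dichloride from 18 (CrCl2 in place of Br) | O=C/C=C(/CO[Si](C)(C)C(C)(C)C)CC/C=C(\C[C@@H](OC(=O)CC(C)C)/C=C(\C[Cr](Cl)Cl)C(=O)OC)C(OCC)OCC | intermediate
20 | chromium dichloride alkoxide of the ring-closed 6-hydroxy methyl ester (ten-membered ring formed, lactone not yet closed) | C=C(C(=O)OC)[C@H]1[C@H](O[Cr](Cl)Cl)/C=C(/CO[Si](C)(C)C(C)(C)C)CC/C=C(/C(OCC)OCC)C[C@H]1OC(=O)CC(C)C | intermediate
21 | (3aR,4R,6E,10E,11aR)-10-({[tert-butyl(dimethyl)silyl]oxy}methyl)-6-(diethoxymethyl)-3-methylidene-2-oxo-2,3,3a,4,5,8,9,11a-octahydrocyclodeca[b]furan-4-yl 3-methylbutanoate | C=C1C(=O)O[C@@H]2/C=C(/CO[Si](C)(C)C(C)(C)C)CC/C=C(/C(OCC)OCC)C[C@@H](OC(=O)CC(C)C)[C@@H]12 | intermediate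
22 | (3aR,4R,6E,10E,11aR)-6-formyl-10-(hydroxymethyl)-3-methylidene-2-oxo-2,3,3a,4,5,8,9,11a-octahydrocyclodeca[b]furan-4-yl 3-methylbutanoate | C=C1C(=O)O[C@@H]2/C=C(/CO)CC/C=C(/C=O)C[C@@H](OC(=O)CC(C)C)[C@@H]12 | target

## Step count and risks

Total steps: 11. Longest linear sequence: 9 steps (steps 1, 2, 5–11; the branch through steps 3, 4, 5–11 is equally long).

Most likely to fail, in order:

Step 10. The allylchromium carries the C8 isovalerate next to the reacting carbon, so 1,4-elimination of the carboxylate to a dienoate can compete with ring closure. The sense of induction from C8 (and trans versus cis fusion) is a prediction, and oligomerisation is possible. Fallback: set out from alcohol 16 and convert it (ClCO2Me, pyridine, CH2Cl2) into the C7 allylic methyl carbonate F1. Close the ring by palladium umpolung instead of a stoichiometric divalent chromium Barbier reaction: catalytic Pd(PPh3)4 ionises F1 to a π-allylpalladium, InI reduces this to a more covalent allylindium under high dilution in THF, and this adds to the C6 aldehyde at C7. The indium alkoxide lactonises and the fallback comes back to the route at 21.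

Step 3. The α-acetal alkenylcuprate 7 may lose ethoxide to an alkoxyallene before the epoxide is opened, or the epoxide opening may be too slow below −25 °C. Fallback: set out from 5, form the same cuprate and quench it with I2 to isolate (3Z)-5,5-diethoxy-4-iodopenta-1,3-diene F2. Convert F2 by iodine–lithium exchange (t-BuLi, Et2O, −78 °C) into the configurationally stable alkenyllithium and open epoxide 6 with it in the presence of BF3·OEt2 at −78 °C. This replaces the one-flask cuprate alkylation with a stepwise organolithium route and comes back at 9.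

Step 8. The vinylalane must distinguish two aldehydes, and the aluminium alkoxide 15 sits next to the C8 ester, so acyl migration or attack at C6 can lower the yield. Fallback: set out from 14 and use a catalytic amine-mediated Morita–Baylis–Hillman reaction with methyl acrylate (DABCO, MeOH, rt) in place of the preformed organoaluminium. Conjugated β,β-disubstituted aldehydes are inert to this reaction, so only the α-acyloxy aldehyde reacts, and the fallback comes back at 16 without any new isolated compound.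

## Further compounds

F1 | step 10 | methyl (4R,6E,10E)-10-({[tert-butyl(dimethyl)silyl]oxy}methyl)-6-(diethoxymethyl)-3-[(methoxycarbonyl)oxy]-2-methylidene-4-[(3-methylbutanoyl)oxy]-12-oxododeca-6,10-dienoate | O=C/C=C(/CO[Si](C)(C)C(C)(C)C)CC/C=C(\C[C@@H](OC(=O)CC(C)C)C(OC(=O)OC)C(=C)C(=O)OC)C(OCC)OCC
F2 | step 3 | (3Z)-5,5-diethoxy-4-iodopenta-1,3-diene | C=C/C=C(\I)C(OCC)OCC
F0 | step 8 | none | none
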